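2.50 × 10⁻⁴ M of pre-initiator goes into each flask, gamma and alpha, so if each unit started one chain you would read 40.0 monomer units per chain.

| flask | free monomer | pre-initiator | time |
|---|---|---|---|
| gamma | 0.010 M | 2.5 mol% | 20 min |
| alpha | 0.010 M | 2.5 mol% | 60 min |

    free monomer + initiator → living end + monomer in chains (k1 = 0.179 /M/s)
    free monomer + living end → monomer in chains + living end, rate k2*[living end]*[free monomer] (k2 = 219 /M/s)
    pre-initiator ⇌ initiator (K3 = 0.35, k3 = 0.0560 /s)
    2 initiator → spent initiator (k4 = 86.7 /M/s)

- a doubled species enters its step squared and goes two at a time
- the average divides the monomer in chains by the number of chains begun, living and dead together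
- run time (gamma): 20 min

* which of the two ends with the longer chains by the average number of monomer units in a chain (chains begun, living or dead) ("neither" if they lie within 10%) (gamma / alpha / neither)
* average number of monomer units in a chain (chains begun, living or dead) at the end, gamma
* average number of monomer units in a chain (chains begun, living or dead) at the end, alpha

But initiator has a second way out. Its supply equilibrates quickly, with a forward half-life of 0.21 min, so c(initiator) starts near 6.48 × 10⁻⁵ M. Each initiator then starts a chain at 0.00179 /s and is lost in pairs at 0.0112 /s, which is faster. The starting share of chain starts is 13.7%, giving a length of 291.

That share is a start value, and it drifts, since chain growth eats the free monomer that chain starting needs. So compare the two uses of free monomer at one moment: c(free monomer) cancels, and growth beats starting by the constants' ratio 1220 times c(living end)/c(initiator). Integrated over the charge with c(initiator) held at its start, this gives 3.26 × 10⁻⁵ M chains.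

Yet c(initiator) does not hold. The pair loss, drawing on the equilibrated reservoir, halves it in 5.72 min. Held at its start, c(initiator) puts free monomer at half of its charge at about 3.89 min, an estimate that comes too early because c(initiator) falls, to near 3.86 × 10⁻⁵ M by then. A second pass with that value moves my estimate of that moment to about 5.05 min, with c(initiator) near 3.44 × 10⁻⁵ M. Putting that value in gives the race count, the chains begun by the time growth has used the charge: 2.37 × 10⁻⁵ M.

My lengths are 421 for gamma and 421 for alpha. Does gamma stop too early? At that count, growth leaves 0.196% of the free monomer by 20 min, so my answer is neither.

The forecast says neither, with 420 and 421, on the ground that “most of the initiator is then lost to the bimolecular step”.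

The simulation gives neither, with 422 in gamma and 424 in alpha; gamma holds 2.35 × 10⁻⁵ M of living end at 20.0 min, against a race count of 2.37 × 10⁻⁵ M. At 4.74 min in gamma, free monomer went into growth 680 times as fast as into new chains, and its half-life by growth was 2.9 min, against 13 min for initiator by chain start. In the neighbour flask with 0.62 mol% of pre-initiator, c(initiator) starts near 1.61 × 10⁻⁵ M, and the same two passes put it near 1.20 × 10⁻⁵ M and then 1.15 × 10⁻⁵ M. With the 90.2% of free monomer used, that gives a race count of 1.30 × 10⁻⁵ M and a length of 691; that flask reads 734.

(The constants are those of an exercise; the result is computed.)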